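Readings and results come from a simulation on assumed constants.

Q in the ash run stands at 0.1347 M at 22 min, and the dispute is over where it stands at 44 min in the larch run, which has the same charge.

| flask | G | X | time |
|---|---|---|---|
| ash | 0.250 M | 0.500 M |  |
| cedar | 0.130 M | 0.380 M |  |
| elm | 0.750 M | 0.500 M |  |
| larch | 0.250 M | 0.500 M | 44 min |

| run | time / min | [Q] / M |
|---|---|---|
| ash run | 1.7 | 0.0286 |
| ash run | 5.1 | 0.0664 |
| ash run | 9.7 | 0.1000 |
| ash run | 15 | 0.1210 |
| ash run | 22 | 0.1347 |
| cedar run | 1.7 | 0.0133 |
| cedar run | 5.1 | 0.0327 |
| cedar run | 9.7 | 0.0509 |
| cedar run | 15 | 0.0617 |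
| cedar run | 22 | 0.0668 |
| elm run | 1.7 | 0.0575 |
| elm run | 5.1 | 0.1434 |
| elm run | 9.7 | 0.2145 |
| elm run | 15 | 0.2604 |
| elm run | 22 | 0.2853 |

(scatter of a reading: 0.001 M)

- Overall: G + X -> Q.
- Constant volume, constant temperature.
- Readings of a species count what is bound in complexes too.
- "The second partner" is X.
- An order is taken over about fifteen percent of the charge, up and down.

* order of the initial rate in [G], near the charge of the ash run, the rate being that where two percent of its G are Q (one fixed amount of Q, the same in the runs compared)
* order of the initial rate in [X], near the charge of the ash run, the rate being that where two percent of its G are Q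
* Q in the larch run at 44 min, as a share of the G charged

My opponent reads the ash run as one irreversible second-order step, G + X -> Q, with G the limiting reagent (0.250 M against 0.500 M of X). She takes her rate constant k from the first ash reading as Q/(t[G]₀[X]₀), which gives 0.135 /M/min. Her integrated law then puts the larch run at 87.2% of the G charged. For the ash run it gives 0.0683 M at 5.1 min, against a reading of 0.0664 M. At 22 min, however, it gives 0.172 M, which is 37.0 times the scatter above the reading.

I hold that Q levels off at a plateau P, and I count turnovers of one clock. That clock is 8.01 min in the ash run: the fill time τ, the time the rate of the first reading needs to make the Q of the last reading, close kin to a relaxation time. After n = t/τ turnovers, I take the gap to P to be exp(−n) of P. The last ash reading has had 2.75 turnovers, so the ash readings put P at 0.144 M. The clock gives 0.101 M at 9.7 min, a reading it did not use, and that reading is 0.1000 M. At 44 min the larch run has had 5.49 turnovers, and my reckoning gives 57.3% of its G. Her law keeps its ground inside the first turnover, as at 5.1 min, which is earlier than τ.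

The forecast, above my figure, gives orders of 0.78 in G and 0.55 in X and 57.7% for the larch run, and says “this looks like a reversible reaction, not a stalled one”.

The flask gives 53.8% in the larch run, 3.5 percentage points below my figure and 33 points below the plain irreversible step, with orders of 0.88 in G and 0.48 in X.

    G + X ⇌ Q (0.5466 /M/min, 0.02634 /min)
    G → Vy (0.04794 /min)
    G + X ⇌ GX, settled at all times (4.830 /M)

A fit with the main steps alone gives 57.6% for the larch run, with a root mean square residual of 8.9 in units of the scatter. In the ash run, τ puts Q at a quarter of the G charged at 4.56 min, and the flask gives 4.59 min. The cedar run reads τ = 8.54 min and P = 0.0723 M, which puts the same mark at 5.10 min, and the flask gives 4.87 min.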